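**Retrosynthetic overview**

- Aspidin PB ⇒ a fully substituted ring A benzaldehyde + propionylfilicinic acid (ring B). The CH2 bridge comes from a one-pot Knoevenagel condensation/Hantzsch-ester hydride transfer, not from the usual formaldehyde (or Mannich) union of two finished monomers.
- Ring A aldehyde ⇒ 2-methylphloroglucinol. The formyl group goes on first and later becomes the bridge carbon. It directs O-methylation to the para OH and leaves a single ring carbon for butanoylation, which fixes the awkward OMe/acyl pattern.
- Ring B ⇒ flopropione by dearomatizing gem-dimethylation.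
- Ring order: ring A stays aromatic from the commercial phenol (steps 1–3); the ring B dienone is created in step 4; the two rings are joined last (step 5).

Assumption: the target SMILES has no stereocentre and no stereogenic double bond, so the compound is achiral and no stereocontrol is needed; the keto–enol tautomer drawn in the SMILES is used for names.

**Route**

Step 1
Reactants: 1 2-methylbenzene-1,3,5-triol (2-methylphloroglucinol)
Product: 3 2,4,6-trihydroxy-3-methylbenzaldehyde, via aryl iminium chloride 2 (not isolated)
Conditions: POCl3 (1.1 equiv), DMF (1.2 equiv), EtOAc, 0 °C to rt; then H2O, 60 °C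
Reagents that add atoms: N,N-dimethylformamide CN(C)C=O; water O
Why: Vilsmeier–Haack formylation: the two open positions of 1 are equivalent and each is flanked by two OH groups, and the mono-iminium salt 2 precipitates from EtOAc, so a second formylation is suppressed before water hydrolyses 2 to the aldehyde.

Step 2
Reactants: 3 2,4,6-trihydroxy-3-methylbenzaldehyde
Product: 4 2,6-dihydroxy-4-methoxy-3-methylbenzaldehyde
Conditions: MeI (1.1 equiv), Li2CO3 (1.1 equiv), DMF, 45 °C
Reagents that add atoms: iodomethane CI
Why: Williamson etherification under weak-base control: the 4-OH, para to the formyl group, is the most acidic and least chelated OH, so Li2CO3 ionises it selectively and it alone is methylated while the two ortho OH groups stay free.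

Step 3
Reactants: 4 2,6-dihydroxy-4-methoxy-3-methylbenzaldehyde
Product: 5 3-butanoyl-2,6-dihydroxy-4-methoxy-5-methylbenzaldehyde
Conditions: PrCOCl (1.2 equiv), AlCl3 (4 equiv), CH2Cl2/MeNO2, 0 °C to rt; then ice, 1 M HCl
Reagents that add atoms: butanoyl chloride CCCC(Cl)=O
Why: Friedel–Crafts acylation (any aryl butanoate formed first undergoes Fries rearrangement under the same AlCl3): 4 has one free ring carbon, activated ortho/ortho/para by OMe, OH and OH, so the regiochemistry is forced, as in the second acylation of an acylphloroglucinol, and the low temperature keeps the OMe group intact.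

Step 4
Reactants: 6 1-(2,4,6-trihydroxyphenyl)propan-1-one (flopropione)
Product: 8 3,5-dihydroxy-6,6-dimethyl-2-propanoylcyclohexa-2,4-dien-1-one, via monomethyl ketone 7 (not isolated)
Conditions: NaOMe (4 equiv), MeI (2.5 equiv), MeOH, 0 °C to rt, N2; then 1 M HCl
Reagents that add atoms: iodomethane CI
Why: Base-mediated C-methylation of the phloroglucinol polyanion: after the first C-methylation (7) the methylated carbon is the most nucleophilic site, so the second MeI gives the dearomatized gem-dimethyl β-triketone 8 (propionylfilicinic acid), the established way from acylphloroglucinols to acylfilicinic acids, with over-methylated by-products removed by crystallisation.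

Step 5
Reactants: 5 3-butanoyl-2,6-dihydroxy-4-methoxy-5-methylbenzaldehyde; 8 3,5-dihydroxy-6,6-dimethyl-2-propanoylcyclohexa-2,4-dien-1-one (propionylfilicinic acid)
Product: 10 aspidin PB, via Knoevenagel alkylidene 9 (not isolated)
Conditions: L-proline (20 mol %), Hantzsch ester (diethyl 2,6-dimethyl-1,4-dihydropyridine-3,5-dicarboxylate, 1.2 equiv), EtOH, 25 to 50 °C, N2
Reagents that add atoms: none
Why: Three-component reductive alkylation (amine-catalysed Knoevenagel condensation, then Hantzsch-ester transfer hydrogenation): the only aldehyde (in 5) condenses with the only nucleophilic ring C–H (in 8) to the alkylidene/o-quinone methide 9, which takes up hydride at the benzylic carbon while addition of a second 8 stays reversible, so only the cross-coupled methylene-bridged product can form and no stereocentre arises.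

**Compound list**

1 | 2-methylbenzene-1,3,5-triol (2-methylphloroglucinol), achiral | Cc1c(O)cc(O)cc1O | starting material
2 | (2,4,6-trihydroxy-3-methylphenyl)methylidene-dimethyliminium chloride, formed in the flask in step 1 | C[N+](C)=Cc1c(O)cc(O)c(C)c1O.[Cl-] | intermediate
3 | 2,4,6-trihydroxy-3-methylbenzaldehyde | O=Cc1c(O)cc(O)c(C)c1O | intermediate
4 | 2,6-dihydroxy-4-methoxy-3-methylbenzaldehyde | O=Cc1c(O)cc(OC)c(C)c1O | intermediate
5 | 3-butanoyl-2,6-dihydroxy-4-methoxy-5-methylbenzaldehyde | CCCC(=O)c1c(O)c(C=O)c(O)c(C)c1OC | intermediate
6 | 1-(2,4,6-trihydroxyphenyl)propan-1-one (flopropione) | CCC(=O)c1c(O)cc(O)cc1O | starting material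
7 | 1-(2,4,6-trihydroxy-3-methylphenyl)propan-1-one, formed in the flask in step 4 | CCC(=O)c1c(O)cc(O)c(C)c1O | intermediate
8 | 3,5-dihydroxy-6,6-dimethyl-2-propanoylcyclohexa-2,4-dien-1-one (propionylfilicinic acid) | CCC(=O)C1=C(O)C=C(O)C(C)(C)C1=O | intermediate
9 | 4-[(3-butanoyl-2,6-dihydroxy-4-methoxy-5-methylphenyl)methylidene]-5-hydroxy-2,2-dimethyl-6-propanoylcyclohex-5-ene-1,3-dione, formed in the flask in step 5 (alkene geometry not defined, o-quinone methide tautomer) | CCCC(=O)c1c(O)c(C=C2C(=O)C(C)(C)C(=O)C(C(=O)CC)=C2O)c(O)c(C)c1OC | intermediate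
10 | aspidin PB: 4-[(3-butanoyl-2,6-dihydroxy-4-methoxy-5-methylphenyl)methyl]-3,5-dihydroxy-6,6-dimethyl-2-propanoylcyclohexa-2,4-dien-1-one, achiral | CCCC(=O)c1c(O)c(CC2=C(O)C(C)(C)C(=O)C(C(=O)CC)=C2O)c(O)c(C)c1OC | target

**Totals and risks**

Total step count: 5. Longest linear sequence: 4 steps (1 → 3 → 4 → 5 → 10, steps 1, 2, 3 and 5); step 4 is the one-step side branch to 8.

Most likely to fail, in order:

Step 5 (key union). This pairing of a chelated, electron-rich aldehyde with an acylfilicinic acid is untested in the reductive alkylation. The aldehyde may condense slowly, or 9 may be held as the bis-adduct with a second 8 or as a cyclic hemiketal. The fallback sets out from 5 and comes back at 10. Reductive amination of 5 with morpholine (NaBH(OAc)3, AcOH, 1,2-dichloroethane, rt) gives the Mannich base 1-[2,4-dihydroxy-6-methoxy-5-methyl-3-(morpholin-4-ylmethyl)phenyl]butan-1-one F1. Heating F1 with 8 in 1,4-dioxane at 90 °C expels morpholine to give the o-quinone methide of ring A, which the nucleophilic ring carbon of 8 traps by Michael addition to give 10.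

Step 3 (butanoylation of an aldehyde-bearing ring). The formyl group deactivates the ring, and AlCl3 may attack the OMe group or the aldehyde. The fallback sets out from 4 and comes back at 10 by changing the order of events. Compound 4 is coupled with 8 under the step 5 conditions. This passes through the transient alkylidene 4-[(2,6-dihydroxy-4-methoxy-3-methylphenyl)methylidene]-5-hydroxy-2,2-dimethyl-6-propanoylcyclohex-5-ene-1,3-dione F2 and gives the des-butanoyl dimer 4-[(2,6-dihydroxy-4-methoxy-3-methylphenyl)methyl]-3,5-dihydroxy-6,6-dimethyl-2-propanoylcyclohexa-2,4-dien-1-one F3. The single remaining aromatic C–H of F3 is then acylated (butanoyl chloride, TiCl4, CH2Cl2, 0 °C; NaHCO3/MeOH work-up to cleave any enol ester), which gives 10. Ring B has no free carbon left to acylate.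

Step 2 (mono-O-methylation). Methylation at an ortho OH or double methylation would cut the yield. The fallback sets out from 3 and comes back at 4. Exhaustive methylation (Me2SO4, K2CO3, acetone, reflux) gives 2,4,6-trimethoxy-3-methylbenzaldehyde F4. AlCl3 (4 equiv, chlorobenzene, 80 °C) then cleaves only the two methoxy groups ortho to the chelating formyl group and leaves the para OMe, which gives 4.

**Further compounds**

F1 | step 5 | 1-[2,4-dihydroxy-6-methoxy-5-methyl-3-(morpholin-4-ylmethyl)phenyl]butan-1-one | CCCC(=O)c1c(O)c(CN2CCOCC2)c(O)c(C)c1OC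
F2 | step 3 | 4-[(2,6-dihydroxy-4-methoxy-3-methylphenyl)methylidene]-5-hydroxy-2,2-dimethyl-6-propanoylcyclohex-5-ene-1,3-dione (alkene geometry not defined) | COc1cc(O)c(C=C2C(=O)C(C)(C)C(=O)C(C(=O)CC)=C2O)c(O)c1C
F3 | step 3 | 4-[(2,6-dihydroxy-4-methoxy-3-methylphenyl)methyl]-3,5-dihydroxy-6,6-dimethyl-2-propanoylcyclohexa-2,4-dien-1-one | COc1cc(O)c(CC2=C(O)C(C)(C)C(=O)C(C(=O)CC)=C2O)c(O)c1C
F4 | step 2 | 2,4,6-trimethoxy-3-methylbenzaldehyde | COc1cc(OC)c(C=O)c(OC)c1C
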